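**Plan**
1. Retrosynthesis: the three benzyl ethers go last. The CH2–C(=O) bond between the α-methylene and the acyl carbon of the arm on the phenolic (4-hydroxy-3-aryloxyphenyl) ring is cut to a vinylarene and 4-(benzyloxy)-2-hydroxybenzaldehyde. That vinyl goes back to a formyl group, the same bond of the guaiacyl-ring arm is cut likewise, and last the aryl C–O bond of the diaryl ether at the benzyloxy ring.
2. Forward: an Ullmann coupling gives the diaryl ether, and a first hydroacylation builds the guaiacyl-ring arm. A Wittig reaction turns the remaining formyl group into vinyl, and a second hydroacylation (the key step) joins the completed half to the last acyl unit. Hydrogenolysis then frees the three phenols.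
3. Enabling feature: the 2-hydroxyl of each 2,4-dihydroxyphenyl ring, ortho to the ketone carbon. In the aldehyde precursor it binds rhodium as a phenoxide next to the formyl C–H bond, so the formyl carbon adds as an acyl–metal unit to the terminal vinyl carbon without decarbonylation. It belongs to the target and is not removed.
4. No ring is formed (all four benzene rings come from the starting materials), and the target has no stereocentre, so no stereochemistry has to be set.

Key step: step 4

Remark: verbenachalcone has no stereocentre, stereogenic axis or configurable double bond, so "single enantiomer" is taken to mean the one achiral compound.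

**Step 1**
Reactants: 1 (2-methoxy-4-vinylphenol); 2 (4-(benzyloxy)-3-bromobenzaldehyde)
Product: 3 4-(benzyloxy)-3-(2-methoxy-4-vinylphenoxy)benzaldehyde
Conditions: CuI (10 mol %), picolinic acid (20 mol %), K3PO4 (2 equiv), BHT (cat.), DMSO, 90 °C
Reagents that add atoms: none
Why: Ullmann-type copper(I)-catalysed O-arylation, in which the picolinate-ligated copper phenoxide of 1 should add to the C–Br bond of 2 and eliminate the diaryl ether; this ligand system suits an ortho-substituted phenol with an ortho-substituted aryl bromide, the formyl, benzyl ether and vinyl groups are spectators, and BHT holds back radical polymerisation of the styrene.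

**Step 2**
Reactants: 3 (4-(benzyloxy)-3-(2-methoxy-4-vinylphenoxy)benzaldehyde); 4 (4-(benzyloxy)-2-hydroxybenzaldehyde, 1.5 equiv)
Product: 5 4-(benzyloxy)-3-{4-[3-(4-benzyloxy-2-hydroxyphenyl)-3-oxopropyl]-2-methoxyphenoxy}benzaldehyde
Conditions: [Rh(cod)OMe]2 (2.5 mol %), bulky BINOL-type phosphoramidite (10 mol %), K3PO4 (10 mol %), 2-MeTHF, 70 °C
Reagents that add atoms: none
Why: Rhodium(I)-catalysed, chelation-assisted intermolecular alkene hydroacylation by a salicylaldehyde, in which the rhodium phenoxide of 4 inserts into its own formyl C–H bond to give an O,C-chelated acyl rhodium hydride that resists decarbonylation, and hydride transfer to the internal vinyl carbon of 3 followed by acyl–alkyl reductive elimination should give the linear ketone; the formyl group of 3 has no ortho-hydroxyl and should not be activated under these conditions.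

**Step 3**
Reactants: 5 (4-(benzyloxy)-3-{4-[3-(4-benzyloxy-2-hydroxyphenyl)-3-oxopropyl]-2-methoxyphenoxy}benzaldehyde)
Product: 6 1-[4-(benzyloxy)-2-hydroxyphenyl]-3-{4-[2-(benzyloxy)-5-vinylphenoxy]-3-methoxyphenyl}propan-1-one
Conditions: Ph3PCH3Br (3 equiv), KOtBu (3 equiv), THF, 0 °C to rt; aq. NH4Cl
Reagents that add atoms: methyltriphenylphosphonium bromide, C[P+](c1ccccc1)(c1ccccc1)c1ccccc1.[Br-]
Why: Wittig methylenation, selective for the aldehyde because the aryl ketone is far less electrophilic and is further deactivated as its ortho-phenoxide under the basic conditions; the excess ylide covers the acidic phenol, which returns on work-up.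

**Step 4**
Reactants: 6 (1-[4-(benzyloxy)-2-hydroxyphenyl]-3-{4-[2-(benzyloxy)-5-vinylphenoxy]-3-methoxyphenyl}propan-1-one); 4 (4-(benzyloxy)-2-hydroxybenzaldehyde, 1.5 equiv)
Product: 7 1-[4-(benzyloxy)-2-hydroxyphenyl]-3-{4-(benzyloxy)-3-[4-(3-(4-benzyloxy-2-hydroxyphenyl)-3-oxopropyl)-2-methoxyphenoxy]phenyl}propan-1-one (tri-O-benzylverbenachalcone)
Conditions: [Rh(cod)OMe]2 (2.5 mol %), bulky BINOL-type phosphoramidite (10 mol %), K3PO4 (10 mol %), 2-MeTHF, 70 °C
Reagents that add atoms: none
Why: Catalytic K3PO4 turns the 2-hydroxyl of 4 into a rhodium(I) phenoxide, from which oxidative addition of the neighbouring formyl C–H bond gives a five-membered O,C-chelated acyl rhodium(III) hydride that is held against decarbonylation; the vinyl group of 6 coordinates, hydride passes to its internal (benzylic) carbon and acyl–alkyl reductive elimination forms the CH2–C(=O) bond at the terminal carbon. The closest known reaction type is the rhodium-catalysed, salicylaldehyde-directed intermolecular hydroacylation of terminal alkenes, which is linear-selective with bulky phosphoramidite ligands and is the reaction already used in step 2. No ring is closed and no stereocentre is formed, the new chain being two methylene groups. The step needs linear over branched regioselectivity: insertion towards the benzylic rhodium alkyl is expected to be reversible and its reductive elimination slowed by the bulky monodentate ligand, and the para-benzyloxy group of the vinylarene lowers the stabilisation of a benzylic Rh–C bond, so the primary alkyl should be the one that eliminates. It also needs chemoselectivity, which the substrate secures because 4 is the only formyl compound present and the 2-hydroxyaryl ketone of 6 can bind rhodium only reversibly, as the product of every such hydroacylation does.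

**Step 5**
Reactants: 7 (tri-O-benzylverbenachalcone)
Product: 8 verbenachalcone
Conditions: H2 (1 atm), 10 % Pd/C, EtOAc–MeOH, rt
Reagents that add atoms: none
Why: Palladium-catalysed hydrogenolysis should cleave the three benzyl aryl ethers, while the diaryl ether, the methyl ether and the two hydrogen-bonded, electron-rich 2-hydroxyaryl ketones should not be reduced at 1 atm and room temperature.

**Compound list**
1 | 2-methoxy-4-vinylphenol (4-vinylguaiacol) | C=Cc1ccc(O)c(OC)c1 | starting material
2 | 4-(benzyloxy)-3-bromobenzaldehyde | O=Cc1ccc(OCc2ccccc2)c(Br)c1 | starting material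
3 | 4-(benzyloxy)-3-(2-methoxy-4-vinylphenoxy)benzaldehyde | C=Cc1ccc(Oc2cc(C=O)ccc2OCc2ccccc2)c(OC)c1 | intermediate
4 | 4-(benzyloxy)-2-hydroxybenzaldehyde | O=Cc1ccc(OCc2ccccc2)cc1O | starting material
5 | 4-(benzyloxy)-3-{4-[3-(4-benzyloxy-2-hydroxyphenyl)-3-oxopropyl]-2-methoxyphenoxy}benzaldehyde | COc1cc(CCC(=O)c2ccc(OCc3ccccc3)cc2O)ccc1Oc1cc(C=O)ccc1OCc1ccccc1 | intermediate
6 | 1-[4-(benzyloxy)-2-hydroxyphenyl]-3-{4-[2-(benzyloxy)-5-vinylphenoxy]-3-methoxyphenyl}propan-1-one | COc1cc(CCC(=O)c2ccc(OCc3ccccc3)cc2O)ccc1Oc1cc(C=C)ccc1OCc1ccccc1 | intermediate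
7 | 1-[4-(benzyloxy)-2-hydroxyphenyl]-3-{4-(benzyloxy)-3-[4-(3-(4-benzyloxy-2-hydroxyphenyl)-3-oxopropyl)-2-methoxyphenoxy]phenyl}propan-1-one (tri-O-benzylverbenachalcone) | COc1cc(CCC(=O)c2ccc(OCc3ccccc3)cc2O)ccc1Oc1cc(CCC(=O)c2ccc(OCc3ccccc3)cc2O)ccc1OCc1ccccc1 | intermediate
8 | verbenachalcone | COc1cc(CCC(=O)c2ccc(O)cc2O)ccc1Oc1cc(CCC(=O)c2ccc(O)cc2O)ccc1O | target

Total step count: 5. Longest linear sequence: 5 steps (1 → 3 → 5 → 6 → 7 → 8).

**Steps most likely to fail**

Step 4. Hydride may be delivered to the terminal instead of the internal vinyl carbon, so that rhodium ends at the benzylic position and the branched ketone forms; turnover may also be slow because the chelating hydroxy ketone already in 6 occupies the metal. The fallback replaces the hydroacylation by aldol logic and sets out from 5. Claisen–Schmidt condensation of the formyl group of 5 with commercial 1-[4-(benzyloxy)-2-hydroxyphenyl]ethanone (3 equiv, KOH, EtOH, rt) should give (E)-1-[4-(benzyloxy)-2-hydroxyphenyl]-3-{4-(benzyloxy)-3-[4-(3-(4-benzyloxy-2-hydroxyphenyl)-3-oxopropyl)-2-methoxyphenoxy]phenyl}prop-2-en-1-one F1. Hydrogenation of F1 under the conditions of step 5 should saturate the enone double bond and cleave the three benzyl ethers in one operation, so the fallback comes back to the route at 8.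

Step 2. The same regiochemical leakage may occur at a still more electron-rich vinylarene, and rhodium may be lost gradually to a carbonyl complex through decarbonylation of the non-chelating formyl group of 3. The fallback gives up hydroacylation for both arms and sets out from 3. Lemieux–Johnson cleavage of the vinyl group (OsO4 cat., NaIO4, 2,6-lutidine, dioxane–water) should give 4-(benzyloxy)-3-(4-formyl-2-methoxyphenoxy)benzaldehyde F2. Twofold Claisen–Schmidt condensation of F2 with 1-[4-(benzyloxy)-2-hydroxyphenyl]ethanone (KOH, EtOH, rt) should give the bis-chalcone (E)-1-[4-(benzyloxy)-2-hydroxyphenyl]-3-{4-(benzyloxy)-3-[4-((E)-3-(4-benzyloxy-2-hydroxyphenyl)-3-oxoprop-1-enyl)-2-methoxyphenoxy]phenyl}prop-2-en-1-one F3. Hydrogenation of F3 with H2 and Pd/C should reduce both double bonds and remove the benzyl groups, so the fallback comes back at 8.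

Step 1. The vinylphenoxide may oligomerise thermally at 90 °C, and C–O bond formation at copper between two ortho-alkoxy partners may be slow. The fallback reverses the polarity of the benzyloxy-ring carbon and works at room temperature; it sets out from 2. Miyaura borylation (B2pin2, Pd(dppf)Cl2, KOAc, dioxane, 80 °C) should give 4-(benzyloxy)-3-(4,4,5,5-tetramethyl-1,3,2-dioxaborolan-2-yl)benzaldehyde F4. Oxidative removal of the pinacol unit (NaIO4, NH4OAc, acetone–water) should give [2-(benzyloxy)-5-formylphenyl]boronic acid F5. Chan–Lam coupling of F5 with 1 (Cu(OAc)2, pyridine, 4 Å molecular sieves, CH2Cl2, air, rt) should give the diaryl ether, so the fallback comes back at 3.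

**Further compounds**
F1 | step 4 | (E)-1-[4-(benzyloxy)-2-hydroxyphenyl]-3-{4-(benzyloxy)-3-[4-(3-(4-benzyloxy-2-hydroxyphenyl)-3-oxopropyl)-2-methoxyphenoxy]phenyl}prop-2-en-1-one | COc1cc(CCC(=O)c2ccc(OCc3ccccc3)cc2O)ccc1Oc1cc(/C=C/C(=O)c2ccc(OCc3ccccc3)cc2O)ccc1OCc1ccccc1
F2 | step 2 | 4-(benzyloxy)-3-(4-formyl-2-methoxyphenoxy)benzaldehyde | COc1cc(C=O)ccc1Oc1cc(C=O)ccc1OCc1ccccc1
F3 | step 2 | (E)-1-[4-(benzyloxy)-2-hydroxyphenyl]-3-{4-(benzyloxy)-3-[4-((E)-3-(4-benzyloxy-2-hydroxyphenyl)-3-oxoprop-1-enyl)-2-methoxyphenoxy]phenyl}prop-2-en-1-one | COc1cc(/C=C/C(=O)c2ccc(OCc3ccccc3)cc2O)ccc1Oc1cc(/C=C/C(=O)c2ccc(OCc3ccccc3)cc2O)ccc1OCc1ccccc1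
F4 | step 1 | 4-(benzyloxy)-3-(4,4,5,5-tetramethyl-1,3,2-dioxaborolan-2-yl)benzaldehyde | O=Cc1ccc(OCc2ccccc2)c(B2OC(C)(C)C(C)(C)O2)c1
F5 | step 1 | [2-(benzyloxy)-5-formylphenyl]boronic acid | O=Cc1ccc(OCc2ccccc2)c(B(O)O)c1
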